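**Plan** (benzofuran numbering: O1, C2, C3, C3a, C4–C7, C7a; prenyl carbons C1′–C3′)
1. Retrosynthesis: the enol ether O1–C7a is opened to a C2-hydroxy 2-acyl-cyclohexane-1,3,5-trione; the carbocycle is cut at C7–C7a and C3a–C4 into an α-prenyl γ-butyrolactone and a pyran-2,4-dione that carries C4–C7 and the acyl group; the prenyl group is cut at C1′–C2′; the lactone is cut at C3a–C7a with loss of CO.
2. Enabling feature: C7a is at the carboxylic oxidation level (bound to O1 and doubly to the diacyl carbon C7), so ring O1–C2–C3–C3a–C7a is a latent γ-butyrolactone whose carbonyl can be carbon monoxide and whose C3a can be the inner carbon of a terminal alkyne.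
3. Forward: the five-membered ring forms first by cyclocarbonylation (C3a–C7a); the six-membered ring forms second by acyl transfer to C3a and Claisen closure C7→C7a; the furan ring is re-closed last by cyclodehydration of the C2 hydroxyl onto C7a.
4. Stereochemistry: C2 and the side-chain carbinol carbon come from Sharpless epoxidation of geraniol and Payne-type opening (inversion at C2); C3a comes from acylation of the lactone enolate anti to the C2 substituent; the acyl stereocentre comes from (2R)-2-methylbutanoic acid.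

Key step: step 5

Remark: 2-acyl-1,3,5-triones are written as one enol tautomer; the tautomers equilibrate and react as one compound.

Step 1
Reactants: 1 geraniol
Product: 2 [(2S,3S)-3-methyl-3-(4-methylpent-3-en-1-yl)oxiran-2-yl]methanol
Conditions: Ti(OiPr)4 (5 mol %), L-(+)-diethyl tartrate (6 mol %), t-BuOOH, 4 Å MS, CH2Cl2, −20 °C
Reagents that add atoms: tert-butyl hydroperoxide, CC(C)(C)OO
Why: Sharpless asymmetric epoxidation of the allylic alcohol; the L-tartrate ligand directs oxygen to the face that gives the (2S,3S)-epoxide, and the isolated C6–C7 alkene is not touched.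

Step 2
Reactants: 2 [(2S,3S)-3-methyl-3-(4-methylpent-3-en-1-yl)oxiran-2-yl]methanol
Product: 3 (2R,3S)-3,7-dimethyloct-6-ene-1,2,3-triol
Conditions: NaOH (0.5 M in H2O), t-BuOH, 70 °C
Reagents that add atoms: water, O
Why: Payne rearrangement of the epoxy alkoxide to the terminal epoxide and attack of hydroxide at the primary carbon should give the triol; the intramolecular displacement inverts C2 and leaves the tertiary C–O bond intact, which sets the anti (2R,3S) diol.

Step 3
Reactants: 3 (2R,3S)-3,7-dimethyloct-6-ene-1,2,3-triol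
Product: 4 (2R,3S)-2,3-dihydroxy-3,7-dimethyloct-6-en-1-yl 4-methylbenzenesulfonate
Conditions: TsCl, Et3N, Bu2SnO (2 mol %), CH2Cl2, 0 °C → rt
Reagents that add atoms: 4-methylbenzenesulfonyl chloride, Cc1ccc(cc1)S(Cl)(=O)=O
Why: Stannylene-acetal-catalysed sulfonylation of a 1,2-diol activates the primary oxygen, so only C1 should be tosylated and the secondary and tertiary hydroxyls stay free.

Step 4
Reactants: 4 (2R,3S)-2,3-dihydroxy-3,7-dimethyloct-6-en-1-yl 4-methylbenzenesulfonate
Product: 6 (4R,5S)-5,9-dimethyldec-8-en-1-yne-4,5-diol, via epoxy alcohol 5 (not isolated)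
Conditions: LiC≡CH·H2NCH2CH2NH2 (4 equiv), DMSO, rt; H2O work-up
Reagents that add atoms: lithium acetylide (ethylenediamine complex), [Li]C#C
Why: The C2 alkoxide should close the terminal epoxide 5 by intramolecular displacement of the tosylate (retention at C2), and the acetylide then opens it at the primary carbon (SN2 epoxide opening); a Payne equilibrium of 5 with the internal epoxide is harmless because only the terminal epoxide is attacked at a useful rate.

Step 5
Reactants: 6 (4R,5S)-5,9-dimethyldec-8-en-1-yne-4,5-diol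
Product: 7 (5R)-5-[(2S)-2-hydroxy-6-methylhept-5-en-2-yl]-3-methylideneoxolan-2-one
Conditions: PdI2 (5 mol %), PBu3 (5 mol %), CO (7 atm), MeCN, 75 °C
Reagents that add atoms: carbon monoxide, [C-]#[O+]
Why: Carbon monoxide and the secondary hydroxyl should form an alkoxycarbonyl–palladium species on divalent palladium; syn insertion of the alkyne into its Pd–C bond joins the carbonyl carbon (later C7a) to the inner alkyne carbon (later C3a), and protonolysis of the vinyl–palladium bond releases the exo-methylene lactone and the catalyst. The closest known reaction type is the palladium-catalysed cyclocarbonylation of 3-butyn-1-ols to α-methylene-γ-butyrolactones. The five-membered ring closes in a 5-exo-dig mode. No new stereocentre is formed, and C5 of the lactone keeps its configuration because its C–O bond is not broken. The step needs selectivity for the secondary over the tertiary hydroxyl and for the alkyne over the trisubstituted alkene; the first is secured by the lower hindrance of the secondary alcohol and the preference for five- over six-membered closure, the second by the failure of the acylpalladium to insert an unactivated trisubstituted alkene.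

Step 6
Reactants: 7 (5R)-5-[(2S)-2-hydroxy-6-methylhept-5-en-2-yl]-3-methylideneoxolan-2-one
Product: 8 (5R)-3-methylidene-5-[(2S)-6-methyl-2-(triethylsilyloxy)hept-5-en-2-yl]oxolan-2-one
Conditions: Et3SiOSO2CF3, 2,6-lutidine, CH2Cl2, −78 → 0 °C
Reagents that add atoms: triethylsilyl trifluoromethanesulfonate, CC[Si](CC)(CC)OS(=O)(=O)C(F)(F)F
Why: Silyl triflate with a hindered pyridine base silylates tertiary alcohols (silyl ether protection), which masks the only remaining O–H before the enolate steps.

Step 7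
Reactants: 8 (5R)-3-methylidene-5-[(2S)-6-methyl-2-(triethylsilyloxy)hept-5-en-2-yl]oxolan-2-one
Product: 9 (5R)-3-(3-methylbut-2-en-1-yl)-5-[(2S)-6-methyl-2-(triethylsilyloxy)hept-5-en-2-yl]oxolan-2-one (mixture of C3 epimers)
Conditions: Me2C=CHMgBr, CuI (10 mol %), THF, −40 °C; H2O work-up
Reagents that add atoms: (2-methylprop-1-en-1-yl)magnesium bromide, CC(C)=C[Mg]Br
Why: Copper-catalysed conjugate addition of the alkenyl Grignard reagent to the α-methylene lactone builds the prenyl group (C1′–C2′ bond); the new C3 stereocentre forms unselectively, which does not matter because it is enolised in step 11.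

Step 8
Reactants: 10 tert-butyl 3-oxobutanoate
Product: 11 tert-butyl 2,2-dimethyl-3-oxobutanoate
Conditions: MeI (2.5 equiv), K2CO3, acetone, reflux
Reagents that add atoms: iodomethane, CI
Why: Double C-alkylation of the acetoacetate enolate blocks C2, so that the ketone can later enolise only at its methyl group.

Step 9
Reactants: 11 tert-butyl 2,2-dimethyl-3-oxobutanoate; 12 (2R)-2-methylbutanoic acid
Product: 14 tert-butyl (6R)-2,2,6-trimethyl-3,5-dioxooctanoate, via acyl imidazole 13 (not isolated)
Conditions: 12, 1,1′-carbonyldiimidazole, THF, rt; added to 11 (2 equiv), LiN(iPr)2 (2 equiv), THF, −78 → 0 °C; AcOH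
Reagents that add atoms: none
Why: The kinetic lithium enolate of 11 is C-acylated by the N-acylimidazole 13 (crossed Claisen condensation to a 1,3-diketone, the second equivalent of enolate serving as base); at −78 °C the α-stereocentre of the acyl donor should not be enolised.

Step 10
Reactants: 14 tert-butyl (6R)-2,2,6-trimethyl-3,5-dioxooctanoate
Product: 16 6-[(2R)-butan-2-yl]-3,3-dimethyl-2H-pyran-2,4(3H)-dione, via diketo acid 15 (not isolated)
Conditions: CF3CO2H, (CF3CO)2O, CH2Cl2, 0 °C → rt
Reagents that add atoms: none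
Why: Acid cleaves the tert-butyl ester and the anhydride activates acid 15, whose enol oxygen closes the six-membered enol lactone (6-exo-trig O-acylation, the usual pyranone closure of 3,5-dioxo acids); the gem-dimethyl group prevents aromatisation, so the ring keeps an acylating enol-ester carbonyl.

Step 11
Reactants: 9 (5R)-3-(3-methylbut-2-en-1-yl)-5-[(2S)-6-methyl-2-(triethylsilyloxy)hept-5-en-2-yl]oxolan-2-one (mixture of C3 epimers); 16 6-[(2R)-butan-2-yl]-3,3-dimethyl-2H-pyran-2,4(3H)-dione
Product: 18 (6S)-6-[(2R,3S)-2-hydroxy-3,7-dimethyl-3-(triethylsilyloxy)oct-6-en-1-yl]-2,2-dimethyl-4-[(2R)-2-methylbutanoyl]-6-(3-methylbut-2-en-1-yl)cyclohexane-1,3,5-trione, via C-acylated lactone 17 (not isolated)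
Conditions: LiN(iPr)2 (1.05 equiv), THF, −78 °C; 16 (1.2 equiv), −78 → 0 °C, then 40 °C; AcOH
Reagents that add atoms: none
Why: Proposed new method: the lithium enolate of 9 should attack the enol-lactone carbonyl C2 of 16 (closest known reaction type: C-acylation of ester enolates by enol esters or aryl esters) from the face anti to the C5 substituent, as is general for α-substituted γ-butyrolactone enolates, which sets the quaternary centre and gives 17 as its lithium 1,3-diketonate; the central carbon of that diketonate then closes the six-membered ring on the lactone carbonyl (intramolecular Claisen condensation, 6-exo-trig) with opening of the lactone to the C2 alkoxide, which is protonated by the acidic triketone.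

Step 12
Reactants: 18 (6S)-6-[(2R,3S)-2-hydroxy-3,7-dimethyl-3-(triethylsilyloxy)oct-6-en-1-yl]-2,2-dimethyl-4-[(2R)-2-methylbutanoyl]-6-(3-methylbut-2-en-1-yl)cyclohexane-1,3,5-trione
Product: 20 (2R,3aS)-2-[(2S)-2-hydroxy-6-methylhept-5-en-2-yl]-5,5-dimethyl-7-[(2R)-2-methylbutanoyl]-3a-(3-methylbut-2-en-1-yl)-3,3a-dihydro-1-benzofuran-4,6(2H,5H)-dione, via diol trione 19 (not isolated)
Conditions: TsOH·H2O (10 mol %), MeOH, 0 °C → rt; then PhMe, 4 Å MS, 40 °C
Reagents that add atoms: none
Why: Acid removes the silyl ether and catalyses the intramolecular vinylogous esterification (hemiketal of the C2 hydroxyl at C7a, then dehydration towards C7, 5-exo-trig); the other carbonyl next to C3a (C4) lies between two quaternary carbons and cannot dehydrate, so only the target ring fusion should form and no stereocentre is touched.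

**Compound list**
1 | geraniol, (2E)-3,7-dimethylocta-2,6-dien-1-ol | CC(C)=CCC/C(C)=C/CO | starting material
2 | [(2S,3S)-3-methyl-3-(4-methylpent-3-en-1-yl)oxiran-2-yl]methanol | OC[C@@H]1O[C@@]1(C)CCC=C(C)C | intermediate
3 | (2R,3S)-3,7-dimethyloct-6-ene-1,2,3-triol | OC[C@@H](O)[C@@](C)(O)CCC=C(C)C | intermediate
4 | (2R,3S)-2,3-dihydroxy-3,7-dimethyloct-6-en-1-yl 4-methylbenzenesulfonate | Cc1ccc(cc1)S(=O)(=O)OC[C@@H](O)[C@@](C)(O)CCC=C(C)C | intermediate
5 | (2S)-6-methyl-2-[(2R)-oxiran-2-yl]hept-5-en-2-ol | C1O[C@H]1[C@@](C)(O)CCC=C(C)C | intermediate (not isolated)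
6 | (4R,5S)-5,9-dimethyldec-8-en-1-yne-4,5-diol | C#CC[C@@H](O)[C@@](C)(O)CCC=C(C)C | intermediate
7 | (5R)-5-[(2S)-2-hydroxy-6-methylhept-5-en-2-yl]-3-methylideneoxolan-2-one | C=C1C[C@@H](OC1=O)[C@@](C)(O)CCC=C(C)C | intermediate
8 | (5R)-3-methylidene-5-[(2S)-6-methyl-2-(triethylsilyloxy)hept-5-en-2-yl]oxolan-2-one | C=C1C[C@@H](OC1=O)[C@@](C)(O[Si](CC)(CC)CC)CCC=C(C)C | intermediate
9 | (5R)-3-(3-methylbut-2-en-1-yl)-5-[(2S)-6-methyl-2-(triethylsilyloxy)hept-5-en-2-yl]oxolan-2-one (mixture of C3 epimers) | CC(C)=CCC1C[C@@H](OC1=O)[C@@](C)(O[Si](CC)(CC)CC)CCC=C(C)C | intermediate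
10 | tert-butyl 3-oxobutanoate | CC(=O)CC(=O)OC(C)(C)C | starting material
11 | tert-butyl 2,2-dimethyl-3-oxobutanoate | CC(=O)C(C)(C)C(=O)OC(C)(C)C | intermediate
12 | (2R)-2-methylbutanoic acid | CC[C@@H](C)C(O)=O | starting material
13 | (2R)-1-(1H-imidazol-1-yl)-2-methylbutan-1-one | CC[C@@H](C)C(=O)n1ccnc1 | intermediate (not isolated)
14 | tert-butyl (6R)-2,2,6-trimethyl-3,5-dioxooctanoate | CC[C@@H](C)C(=O)CC(=O)C(C)(C)C(=O)OC(C)(C)C | intermediate
15 | (6R)-2,2,6-trimethyl-3,5-dioxooctanoic acid | CC[C@@H](C)C(=O)CC(=O)C(C)(C)C(O)=O | intermediate (not isolated)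
16 | 6-[(2R)-butan-2-yl]-3,3-dimethyl-2H-pyran-2,4(3H)-dione | CC[C@@H](C)C1=CC(=O)C(C)(C)C(=O)O1 | intermediate
17 | (3R,5R)-3-(3-methylbut-2-en-1-yl)-5-[(2S)-6-methyl-2-(triethylsilyloxy)hept-5-en-2-yl]-3-[(6R)-2,2,6-trimethyl-3,5-dioxooctanoyl]oxolan-2-one | CC[C@@H](C)C(=O)CC(=O)C(C)(C)C(=O)[C@@]1(CC=C(C)C)C[C@@H](OC1=O)[C@@](C)(O[Si](CC)(CC)CC)CCC=C(C)C | intermediate (not isolated)
18 | (6S)-6-[(2R,3S)-2-hydroxy-3,7-dimethyl-3-(triethylsilyloxy)oct-6-en-1-yl]-2,2-dimethyl-4-[(2R)-2-methylbutanoyl]-6-(3-methylbut-2-en-1-yl)cyclohexane-1,3,5-trione (enol tautomer drawn) | CC[C@@H](C)C(=O)C1=C(O)[C@](CC=C(C)C)(C[C@@H](O)[C@@](C)(O[Si](CC)(CC)CC)CCC=C(C)C)C(=O)C(C)(C)C1=O | intermediate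
19 | (6S)-6-[(2R,3S)-2,3-dihydroxy-3,7-dimethyloct-6-en-1-yl]-2,2-dimethyl-4-[(2R)-2-methylbutanoyl]-6-(3-methylbut-2-en-1-yl)cyclohexane-1,3,5-trione (enol tautomer drawn) | CC[C@@H](C)C(=O)C1=C(O)[C@](CC=C(C)C)(C[C@@H](O)[C@@](C)(O)CCC=C(C)C)C(=O)C(C)(C)C1=O | intermediate (not isolated)
20 | (2R,3aS)-2-[(2S)-2-hydroxy-6-methylhept-5-en-2-yl]-5,5-dimethyl-7-[(2R)-2-methylbutanoyl]-3a-(3-methylbut-2-en-1-yl)-3,3a-dihydro-1-benzofuran-4,6(2H,5H)-dione | CC[C@@H](C)C(=O)C1=C2O[C@@H]([C@@](C)(O)CCC=C(C)C)C[C@]2(CC=C(C)C)C(=O)C(C)(C)C1=O | target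

**Count**
Total steps: 12. Longest linear sequence: 9 steps (steps 1–7, 11 and 12); steps 8–10 make the pyran-2,4-dione 16.

**Steps most likely to fail**

1. Step 11 (Proposed new method). The risks are proton transfer from the γ-C–H of 16 to the lactone enolate (which would also erode the acyl stereocentre), attack at C6 of 16 instead of the lactone carbonyl, slow bond formation between two fully substituted carbons, and incomplete Claisen closure. The fallback sets out from 9 and uses known chemistry only. tert-Butyl ester 11 is cleaved with CF3CO2H to 2,2-dimethyl-3-oxobutanoic acid F1, which oxalyl chloride converts into 2,2-dimethyl-3-oxobutanoyl chloride F2. The lithium enolate of 9 (LiN(iPr)2, THF, −78 °C) is C-acylated by F2, again anti to the C5 substituent, to give the methyl ketone (3R,5R)-3-(2,2-dimethyl-3-oxobutanoyl)-3-(3-methylbut-2-en-1-yl)-5-[(2S)-6-methyl-2-(triethylsilyloxy)hept-5-en-2-yl]oxolan-2-one F3. LiN(SiMe3)2 (2.2 equiv) then forms the only possible ketone enolate (at the methyl group), which closes the ring on the lactone carbonyl (Dieckmann-type Claisen condensation) to the hydroxy trione (6S)-6-[(2R,3S)-2-hydroxy-3,7-dimethyl-3-(triethylsilyloxy)oct-6-en-1-yl]-2,2-dimethyl-6-(3-methylbut-2-en-1-yl)cyclohexane-1,3,5-trione F4. C-acylation of F4 with acid 12 (N,N′-dicyclohexylcarbodiimide, 4-dimethylaminopyridine; O-acylation of the enol followed by acyl shift to carbon) comes back to the route at 18.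

2. Step 5. The risks are inhibition of the catalyst by chelation of the 1,2-diol, competing six-membered closure through the tertiary hydroxyl, and oligomerisation of the alkyne. The fallback sets out from 6. Syn-stannylcupration with Me3SnCu·SMe2 in THF/MeOH at −63 °C places tin on the inner alkyne carbon and gives (4R,5S)-5,9-dimethyl-2-(trimethylstannyl)deca-1,8-diene-4,5-diol F5. Iododestannylation (I2, CH2Cl2, 0 °C) gives (4R,5S)-2-iodo-5,9-dimethyldeca-1,8-diene-4,5-diol F6. Carbonylation with Pd(PPh3)4 (zerovalent palladium), CO and Et3N in MeCN then proceeds by oxidative addition, CO insertion and O-acylation by the secondary hydroxyl, and comes back to the route at 7.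

3. Step 4. The risks are reversal of the epoxide closure by Payne rearrangement with opening of the internal epoxide at C2, and base-induced elimination of the tosylate. The fallback sets out from 4 and avoids any free epoxy alkoxide. The diol is protected with 2,2-dimethoxypropane and pyridinium 4-methylbenzenesulfonate as the acetonide [(4R,5S)-2,2,5-trimethyl-5-(4-methylpent-3-en-1-yl)-1,3-dioxolan-4-yl]methyl 4-methylbenzenesulfonate F7. Direct SN2 displacement of the tosylate with LiC≡CSiMe3 in THF/DMPU gives trimethyl{3-[(4R,5S)-2,2,5-trimethyl-5-(4-methylpent-3-en-1-yl)-1,3-dioxolan-4-yl]prop-1-yn-1-yl}silane F8. K2CO3 in MeOH removes the silyl group to give (4S,5R)-2,2,4-trimethyl-4-(4-methylpent-3-en-1-yl)-5-(prop-2-yn-1-yl)-1,3-dioxolane F9. Aqueous acetic acid then removes the acetonide and comes back to the route at 6.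

**Further compounds**
F1 | step 11 | 2,2-dimethyl-3-oxobutanoic acid | CC(=O)C(C)(C)C(O)=O
F2 | step 11 | 2,2-dimethyl-3-oxobutanoyl chloride | CC(=O)C(C)(C)C(Cl)=O
F3 | step 11 | (3R,5R)-3-(2,2-dimethyl-3-oxobutanoyl)-3-(3-methylbut-2-en-1-yl)-5-[(2S)-6-methyl-2-(triethylsilyloxy)hept-5-en-2-yl]oxolan-2-one | CC(=O)C(C)(C)C(=O)[C@@]1(CC=C(C)C)C[C@@H](OC1=O)[C@@](C)(O[Si](CC)(CC)CC)CCC=C(C)C
F4 | step 11 | (6S)-6-[(2R,3S)-2-hydroxy-3,7-dimethyl-3-(triethylsilyloxy)oct-6-en-1-yl]-2,2-dimethyl-6-(3-methylbut-2-en-1-yl)cyclohexane-1,3,5-trione | CC(C)=CC[C@]1(C[C@@H](O)[C@@](C)(O[Si](CC)(CC)CC)CCC=C(C)C)C(=O)CC(=O)C(C)(C)C1=O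
F5 | step 5 | (4R,5S)-5,9-dimethyl-2-(trimethylstannyl)deca-1,8-diene-4,5-diol | C=C(C[C@@H](O)[C@@](C)(O)CCC=C(C)C)[Sn](C)(C)C
F6 | step 5 | (4R,5S)-2-iodo-5,9-dimethyldeca-1,8-diene-4,5-diol | C=C(I)C[C@@H](O)[C@@](C)(O)CCC=C(C)C
F7 | step 4 | [(4R,5S)-2,2,5-trimethyl-5-(4-methylpent-3-en-1-yl)-1,3-dioxolan-4-yl]methyl 4-methylbenzenesulfonate | Cc1ccc(cc1)S(=O)(=O)OC[C@H]1OC(C)(C)O[C@@]1(C)CCC=C(C)C
F8 | step 4 | trimethyl{3-[(4R,5S)-2,2,5-trimethyl-5-(4-methylpent-3-en-1-yl)-1,3-dioxolan-4-yl]prop-1-yn-1-yl}silane | C[Si](C)(C)C#CC[C@H]1OC(C)(C)O[C@@]1(C)CCC=C(C)C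
F9 | step 4 | (4S,5R)-2,2,4-trimethyl-4-(4-methylpent-3-en-1-yl)-5-(prop-2-yn-1-yl)-1,3-dioxolane | C#CC[C@H]1OC(C)(C)O[C@@]1(C)CCC=C(C)C
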